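## Retrosynthetic overview

1. Feature used: in the oxolane, C2 and C5 are unsubstituted CH2 groups flanking C3 (bears the aryl carbinol carbon C7) and C4 (bears the benzyl group); with C7 as a ketone this is a 3-aroyl-oxolane.
2. 21 ⇐ 18: reagent-controlled reduction of the C7 ketone, then removal of the benzyl ether (benzyl ring) and the pivalate (aroyl ring).
3. 18 ⇐ 17 (key): C4–C5 and C2–C3 are cut together. The oxolane, the only ring made in the route, comes from the formaldehyde acetal of a 2-aryl-2-alkenyl-1,2-diol by oxocarbenium–alkene cyclisation and 1,2-shift of the ring CH2.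
4. 17 ⇐ 15 ⇐ 11 + 6: the tertiary carbinol, the one stereocentre that enters the key step, is set by catalytic asymmetric addition of an (E)-alkenylzinc to an α-silyloxy aryl ketone.
5. 11 ⇐ acetosyringone 7; 6 ⇐ syringaldehyde 1; both aryl rings are bought.

Key step: step 11

Remark (protecting groups): the phenol of the ring on the carbinol carbon is carried as a pivalate, not an ether. An electron-poor aryl group makes the tertiary, benzylic and allylic C–O bond of 15 and 17 harder to ionise, lowers the tendency of the aryl group to shift in step 11, and shields the C7–O bond in step 13. The other ring, insulated by CH2, keeps a benzyl ether.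

Assumption (step 8): the ligand antipode that gives (S)-adducts from acetophenone (Si-face addition) is taken to add to the spatially equivalent face of 11 (its Re face, CH2OTBS in place of CH3), which gives the (S)-carbinol. If the sense found is the opposite, the mirror-image ligand is used and nothing else changes.

## Route

Step 1
Reactants: 1 syringaldehyde
Product: 2 4-(benzyloxy)-3,5-dimethoxybenzaldehyde
Conditions: BnBr, K2CO3, DMF, 60 °C
Reagents that add atoms: benzyl bromide, BrCc1ccccc1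
Why: Williamson ether synthesis on the phenoxide; the aldehyde is inert to carbonate.

Step 2
Reactants: 2 4-(benzyloxy)-3,5-dimethoxybenzaldehyde
Product: 3 [4-(benzyloxy)-3,5-dimethoxyphenyl]methanol
Conditions: NaBH4, MeOH, 0 °C
Reagents that add atoms: none
Why: Borohydride reduction of an aromatic aldehyde; the aryl benzyl ether is not affected.

Step 3
Reactants: 3 [4-(benzyloxy)-3,5-dimethoxyphenyl]methanol
Product: 4 2-(benzyloxy)-5-(bromomethyl)-1,3-dimethoxybenzene
Conditions: PBr3, CH2Cl2, 0 °C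
Reagents that add atoms: phosphorus tribromide, BrP(Br)Br
Why: Bromination of a benzylic alcohol through its phosphite ester (SN2); the electron-rich bromide is used at once, without storage.

Step 4
Reactants: 4 2-(benzyloxy)-5-(bromomethyl)-1,3-dimethoxybenzene; 5 ethynylmagnesium bromide (excess)
Product: 6 2-(benzyloxy)-1,3-dimethoxy-5-(prop-2-yn-1-yl)benzene
Conditions: CuBr·SMe2 (10 mol%), THF, 0 → 40 °C
Reagents that add atoms: ethynylmagnesium bromide (5), C#C[Mg]Br
Why: Copper-catalysed sp3–sp coupling of a benzylic bromide with an alkynyl Grignard reagent; excess acetylide and mild temperature should hold back double benzylation and alkyne-to-allene isomerisation.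

Step 5
Reactants: 7 acetosyringone
Product: 8 4-acetyl-2,6-dimethoxyphenyl pivalate
Conditions: PivCl, Et3N, DMAP (cat.), CH2Cl2, 0 °C → rt
Reagents that add atoms: pivaloyl chloride, CC(C)(C)C(Cl)=O
Why: DMAP-catalysed O-acylation of the phenol; the hindered ester is chosen because it must survive Ti(OiPr)4, fluoride, acid, SnCl4 and borane later on.

Step 6
Reactants: 8 4-acetyl-2,6-dimethoxyphenyl pivalate
Product: 9 4-[1-(tert-butyldimethylsilyloxy)ethenyl]-2,6-dimethoxyphenyl pivalate
Conditions: TBSOTf, Et3N, CH2Cl2, 0 °C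
Reagents that add atoms: tert-butyldimethylsilyl triflate, CC(C)(C)[Si](C)(C)OS(=O)(=O)C(F)(F)F
Why: Soft enolisation and O-silylation of an aryl methyl ketone, which has only one enolisable position.

Step 7
Reactants: 9 4-[1-(tert-butyldimethylsilyloxy)ethenyl]-2,6-dimethoxyphenyl pivalate
Product: 11 4-[2-(tert-butyldimethylsilyloxy)acetyl]-2,6-dimethoxyphenyl pivalate, via 2-aryl-2-silyloxyoxirane 10 (not isolated)
Conditions: mCPBA (1.1 equiv), NaHCO3, CH2Cl2, −10 → 0 °C
Reagents that add atoms: mCPBA, OOC(=O)c1cccc(Cl)c1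
Why: Rubottom oxidation: epoxidation of the silyl enol ether, opening of the silyloxy-oxirane and 1,4-shift of silicon to the new oxygen should give the α-silyloxy ketone directly, the bicarbonate buffer protecting the silyl group.

Step 8
Reactants: 6 2-(benzyloxy)-1,3-dimethoxy-5-(prop-2-yn-1-yl)benzene; 11 4-[2-(tert-butyldimethylsilyloxy)acetyl]-2,6-dimethoxyphenyl pivalate
Product: 14 4-[(2S,3E)-5-(4-benzyloxy-3,5-dimethoxyphenyl)-1-(tert-butyldimethylsilyloxy)-2-hydroxypent-3-en-2-yl]-2,6-dimethoxyphenyl pivalate, via (E)-alkenylzirconocene chloride 12 (not isolated), via (E)-alkenyl(methyl)zinc 13 (not isolated)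
Conditions: Cp2Zr(H)Cl, CH2Cl2, rt; Me2Zn, toluene, −78 °C; then 11, Ti(OiPr)4 (1.2 equiv), C2-symmetric bis(sulfonamide) diol ligand (trans-cyclohexane-1,2-diamine / 2-exo-hydroxy-camphor-10-sulfonyl; 10 mol%), rt; aq. NH4Cl
Reagents that add atoms: none
Why: syn-Hydrozirconation of the terminal alkyne fixes the E geometry, Zr-to-Zn transmetalation gives the alkenylzinc, and its titanium/bis(sulfonamide)-diol-catalysed 1,2-addition (catalytic asymmetric alkenylation of a ketone) sets the tertiary carbinol by ligand control on the Re face, with aryl versus CH2OTBS read as aryl versus alkyl and the poorly chelating silyl ether not opening an uncatalysed pathway.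

Step 9
Reactants: 14 4-[(2S,3E)-5-(4-benzyloxy-3,5-dimethoxyphenyl)-1-(tert-butyldimethylsilyloxy)-2-hydroxypent-3-en-2-yl]-2,6-dimethoxyphenyl pivalate
Product: 15 4-[(2S,3E)-5-(4-benzyloxy-3,5-dimethoxyphenyl)-1,2-dihydroxypent-3-en-2-yl]-2,6-dimethoxyphenyl pivalate
Conditions: HF·pyridine, pyridine, THF, 0 °C → rt
Reagents that add atoms: none
Why: Fluoride cleavage of the primary silyl ether under buffered conditions that should spare the tertiary allylic carbinol, the aryl pivalate and the alkene.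

Step 10
Reactants: 15 4-[(2S,3E)-5-(4-benzyloxy-3,5-dimethoxyphenyl)-1,2-dihydroxypent-3-en-2-yl]-2,6-dimethoxyphenyl pivalate; 16 dimethoxymethane
Product: 17 4-{(4S)-4-[(E)-3-(4-benzyloxy-3,5-dimethoxyphenyl)prop-1-enyl]-1,3-dioxolan-4-yl}-2,6-dimethoxyphenyl pivalate
Conditions: CH2(OMe)2 (excess), LiBr, TsOH·H2O (cat.), CH2Cl2, rt
Reagents that add atoms: dimethoxymethane (16), COCOC
Why: Acid-catalysed transacetalisation (methoxymethyl ether at the primary hydroxyl, then five-ring closure by the tertiary hydroxyl); the stereocentre is untouched as long as its C–O bond stays intact, which the electron-poor aryl group and the β-oxygen favour.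

Step 11
Reactants: 17 4-{(4S)-4-[(E)-3-(4-benzyloxy-3,5-dimethoxyphenyl)prop-1-enyl]-1,3-dioxolan-4-yl}-2,6-dimethoxyphenyl pivalate
Product: 18 4-{[(3R,4R)-4-(4-benzyloxy-3,5-dimethoxybenzyl)oxolan-3-yl]carbonyl}-2,6-dimethoxyphenyl pivalate
Conditions: SnCl4 (2.5 equiv), CH2Cl2 (0.01 M), −78 → −20 °C; Et3N, then aq. NaHCO3
Reagents that add atoms: none
Why: Tin-assisted cleavage of the dioxolane C2–O3 bond leaves a formaldehyde oxocarbenium ion on the primary oxygen and a tin alkoxide on the carbinol carbon; the (E)-alkene attacks the CH2=O+ carbon through a chair (6-endo Prins, forming C4–C5), and the oxan-4-yl cation collapses by 1,2-shift of the ring CH2 from the carbinol carbon to the cationic carbon (forming C2–C3 and unveiling the aryl ketone), the same bonds resulting if a concerted 2-oxonia-Cope shift is followed by aldol-type closure of the tin enolate. The closest known reaction is the Prins–pinacol rearrangement of 4-alkenyl-1,3-dioxolanes to 3-acyl-oxolanes. The oxolane, the one ring formed, is closed by this ring-contracting 1,2-shift (from the oxonia-Cope side a 5-(enolexo)-endo-trig aldol closure). C4 is set by 1,3-transfer from the dioxolane stereocentre: in the chair the aryl group and the CH2Ar group of the E-alkene are equatorial and the C–O(Sn) bond axial, which from (4S)-17 places the new C–C bond on the face that gives 4R; C3 is set by the suprafacial shift on that chair, which puts the aroyl group trans to the benzyl group (3R), also the more stable epimer, so enolisation cannot erode it. The step needs heterolysis of the acetal C–O bond to win over heterolysis of the tertiary benzylic–allylic C–O bond and over aryl 1,2-shift; the pivalate makes the aryl ring electron-poor, the β-oxygen further disfavours the tertiary cation, and low temperature with high dilution should hold back Friedel–Crafts attack by the benzyloxy-dimethoxyphenyl ring.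

Step 12
Reactants: 18 4-{[(3R,4R)-4-(4-benzyloxy-3,5-dimethoxybenzyl)oxolan-3-yl]carbonyl}-2,6-dimethoxyphenyl pivalate
Product: 19 4-{(S)-[(3R,4R)-4-(4-benzyloxy-3,5-dimethoxybenzyl)oxolan-3-yl](hydroxy)methyl}-2,6-dimethoxyphenyl pivalate
Conditions: Me-CBS (0.5 equiv; enantiomer chosen for the (S)-carbinol), BH3·SMe2, THF, −20 °C; MeOH
Reagents that add atoms: none
Why: Corey–Bakshi–Shibata reduction: with aryl as the larger ketone substituent the chosen oxazaborolidine enantiomer should deliver hydride to the face that gives the (S)-carbinol, the face also favoured by 1,2-induction from C3 (Felkin–Anh, C4 anti to the hydride), so catalyst and substrate are matched; borane leaves the pivalate and the benzyl ether untouched.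

Step 13
Reactants: 19 4-{(S)-[(3R,4R)-4-(4-benzyloxy-3,5-dimethoxybenzyl)oxolan-3-yl](hydroxy)methyl}-2,6-dimethoxyphenyl pivalate
Product: 20 4-{(S)-hydroxy[(3R,4R)-4-(4-hydroxy-3,5-dimethoxybenzyl)oxolan-3-yl]methyl}-2,6-dimethoxyphenyl pivalate
Conditions: H2 (1 atm), Pd/C, EtOAc, rt
Reagents that add atoms: none
Why: Hydrogenolysis of the aryl benzyl ether in a neutral solvent; the benzylic C7–OH should survive because its aryl ring is still acylated and electron-poor.

Step 14
Reactants: 20 4-{(S)-hydroxy[(3R,4R)-4-(4-hydroxy-3,5-dimethoxybenzyl)oxolan-3-yl]methyl}-2,6-dimethoxyphenyl pivalate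
Product: 21 4-{[(3R,4R)-4-[(S)-hydroxy(4-hydroxy-3,5-dimethoxyphenyl)methyl]oxolan-3-yl]methyl}-2,6-dimethoxyphenol
Conditions: K2CO3, MeOH, rt; aq. NH4Cl
Reagents that add atoms: none
Why: Base-catalysed methanolysis of the aryl pivalate (phenoxide as leaving group); room temperature and a buffered work-up should keep the p-hydroxybenzyl alcohol from forming a quinone methide, and no stereocentre is touched.

## Compound list

1 | syringaldehyde (4-hydroxy-3,5-dimethoxybenzaldehyde) | COc1cc(C=O)cc(OC)c1O | starting material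
2 | 4-(benzyloxy)-3,5-dimethoxybenzaldehyde | COc1cc(C=O)cc(OC)c1OCc1ccccc1 | intermediate
3 | [4-(benzyloxy)-3,5-dimethoxyphenyl]methanol | COc1cc(CO)cc(OC)c1OCc1ccccc1 | intermediate
4 | 2-(benzyloxy)-5-(bromomethyl)-1,3-dimethoxybenzene | COc1cc(CBr)cc(OC)c1OCc1ccccc1 | intermediate
5 | ethynylmagnesium bromide | C#C[Mg]Br | starting material
6 | 2-(benzyloxy)-1,3-dimethoxy-5-(prop-2-yn-1-yl)benzene | COc1cc(CC#C)cc(OC)c1OCc1ccccc1 | intermediate
7 | acetosyringone (1-(4-hydroxy-3,5-dimethoxyphenyl)ethanone) | CC(=O)c1cc(OC)c(O)c(OC)c1 | starting material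
8 | 4-acetyl-2,6-dimethoxyphenyl pivalate | CC(=O)c1cc(OC)c(OC(=O)C(C)(C)C)c(OC)c1 | intermediate
9 | 4-[1-(tert-butyldimethylsilyloxy)ethenyl]-2,6-dimethoxyphenyl pivalate | C=C(O[Si](C)(C)C(C)(C)C)c1cc(OC)c(OC(=O)C(C)(C)C)c(OC)c1 | intermediate
10 | 4-[2-(tert-butyldimethylsilyloxy)oxiran-2-yl]-2,6-dimethoxyphenyl pivalate (racemic, not isolated) | CC(C)(C)[Si](C)(C)OC1(CO1)c1cc(OC)c(OC(=O)C(C)(C)C)c(OC)c1 | intermediate
11 | 4-[2-(tert-butyldimethylsilyloxy)acetyl]-2,6-dimethoxyphenyl pivalate | CC(C)(C)[Si](C)(C)OCC(=O)c1cc(OC)c(OC(=O)C(C)(C)C)c(OC)c1 | intermediate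
12 | chloro[(E)-3-(4-benzyloxy-3,5-dimethoxyphenyl)prop-1-enyl]zirconocene (not isolated) | COc1cc(C/C=C/[Zr](Cl)(C2C=CC=C2)C2C=CC=C2)cc(OC)c1OCc1ccccc1 | intermediate
13 | [(E)-3-(4-benzyloxy-3,5-dimethoxyphenyl)prop-1-enyl](methyl)zinc (not isolated) | COc1cc(C/C=C/[Zn]C)cc(OC)c1OCc1ccccc1 | intermediate
14 | 4-[(2S,3E)-5-(4-benzyloxy-3,5-dimethoxyphenyl)-1-(tert-butyldimethylsilyloxy)-2-hydroxypent-3-en-2-yl]-2,6-dimethoxyphenyl pivalate | CC(C)(C)[Si](C)(C)OC[C@@](O)(c1cc(OC)c(OC(=O)C(C)(C)C)c(OC)c1)/C=C/Cc1cc(OC)c(OCc2ccccc2)c(OC)c1 | intermediate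
15 | 4-[(2S,3E)-5-(4-benzyloxy-3,5-dimethoxyphenyl)-1,2-dihydroxypent-3-en-2-yl]-2,6-dimethoxyphenyl pivalate | OC[C@@](O)(c1cc(OC)c(OC(=O)C(C)(C)C)c(OC)c1)/C=C/Cc1cc(OC)c(OCc2ccccc2)c(OC)c1 | intermediate
16 | dimethoxymethane | COCOC | starting material
17 | 4-{(4S)-4-[(E)-3-(4-benzyloxy-3,5-dimethoxyphenyl)prop-1-enyl]-1,3-dioxolan-4-yl}-2,6-dimethoxyphenyl pivalate | C1OC[C@@](O1)(c1cc(OC)c(OC(=O)C(C)(C)C)c(OC)c1)/C=C/Cc1cc(OC)c(OCc2ccccc2)c(OC)c1 | intermediate
18 | 4-{[(3R,4R)-4-(4-benzyloxy-3,5-dimethoxybenzyl)oxolan-3-yl]carbonyl}-2,6-dimethoxyphenyl pivalate | COc1cc(C[C@H]2COC[C@@H]2C(=O)c2cc(OC)c(OC(=O)C(C)(C)C)c(OC)c2)cc(OC)c1OCc1ccccc1 | intermediate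
19 | 4-{(S)-[(3R,4R)-4-(4-benzyloxy-3,5-dimethoxybenzyl)oxolan-3-yl](hydroxy)methyl}-2,6-dimethoxyphenyl pivalate | COc1cc(C[C@H]2COC[C@@H]2[C@H](O)c2cc(OC)c(OC(=O)C(C)(C)C)c(OC)c2)cc(OC)c1OCc1ccccc1 | intermediate
20 | 4-{(S)-hydroxy[(3R,4R)-4-(4-hydroxy-3,5-dimethoxybenzyl)oxolan-3-yl]methyl}-2,6-dimethoxyphenyl pivalate | COc1cc(C[C@H]2COC[C@@H]2[C@H](O)c2cc(OC)c(OC(=O)C(C)(C)C)c(OC)c2)cc(OC)c1O | intermediate
21 | 4-{[(3R,4R)-4-[(S)-hydroxy(4-hydroxy-3,5-dimethoxyphenyl)methyl]oxolan-3-yl]methyl}-2,6-dimethoxyphenol | COc1cc(C[C@H]2COC[C@@H]2[C@H](O)c2cc(OC)c(O)c(OC)c2)cc(OC)c1O | target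

## Step count

Total: 14 steps. Longest linear sequence: 11 steps (1 → 2 → 3 → 4 → 6 → 14 → 15 → 17 → 18 → 19 → 20 → 21); the acetosyringone branch (7 → 11) is 3 steps and joins at step 8.

## Steps most likely to fail

**Step 11.** The stereochemical relay may leak. Rearrangement through the second chair (aryl axial) or a boat, or reversible heterolysis of the tertiary C–O bond before C–C bond formation, would lower the enantiomeric purity of 18 or give its antipode. A formaldehyde acetal is also the least readily ionised acetal. The fallback sets both ring stereocentres without any relay, by auxiliary-controlled conjugate addition and enolate alkylation. It sets out from aldehyde 2 and bromide 4 and comes back at 21. Aldehyde 2 is converted with propane-1,3-dithiol and BF3·OEt2 into 2-[4-(benzyloxy)-3,5-dimethoxyphenyl]-1,3-dithiane F1. Its 2-lithio derivative (n-BuLi, THF, −78 °C) is added to (5R)-5-[(1R,2S,5R)-menthyloxy]furan-2(5H)-one anti to the alkoxy group, and the lactone enolate is alkylated with 4 (DMPU) anti to the new substituent, which should give the (3R,4R,5R)-3-benzyl-4-dithianyl-5-menthyloxy lactone F2. LiAlH4 reduces the lactone and the acetal carbon to the (2R,3R)-2-benzyl-3-dithianyl-butane-1,4-diol F3. TsCl in pyridine closes the ring (mono-tosylate, then displacement) to the (3R,4R)-oxolanyl dithiane F4. MeI and CaCO3 in aqueous MeCN unmask the bis-benzyl ketone F5, the analogue of 18. Corey–Bakshi–Shibata reduction as in step 12 gives the bis-benzyl (S)-carbinol F6, and hydrogenolysis of both benzyl ethers (H2, Pd/C, EtOAc) gives 21.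

**Step 8.** The titanium catalyst may not tell the aryl group from CH2OTBS well enough, or an uncatalysed addition may compete, so that 14 forms with low enantiomeric purity. The fallback replaces asymmetric catalysis by resolution through covalent diastereomers. It sets out from 6 and 11 and comes back at 15. The addition is run as in step 8 with the racemic ligand to give the racemic silyl ether F7, and HF·pyridine gives the racemic diol F8. The primary hydroxyl is esterified with (S)-2-methoxy-2-phenylacetic acid (EDC, DMAP cat., CH2Cl2, 0 °C). The two esters, the (2S)-diol (S)-O-methylmandelate F9 and the (2R)-diol (S)-O-methylmandelate F10, are separated by chromatography or crystallisation. Cold methanolysis of F9 (K2CO3, MeOH, 0 °C), which should cleave the activated primary ester before the hindered aryl pivalate, gives 15.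

**Step 10.** Under the acid needed to activate dimethoxymethane, the tertiary allylic carbinol may ionise (allylic transposition, elimination to a diene, loss of configuration). The fallback avoids Brønsted acid and carries the acetal carbon as a mixed acetal. It sets out from 15 and comes back at 18. The primary hydroxyl is alkylated under basic conditions (MOMCl, iPr2NEt, CH2Cl2, 0 °C) to the primary methoxymethyl ether F11. F11 is then exposed to SnCl4 as in step 11, where loss of methoxide gives the same oxocarbenium ion and the same cyclisation and shift should lead to 18.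

## Further compounds

F1 | step 11 | 2-[4-(benzyloxy)-3,5-dimethoxyphenyl]-1,3-dithiane | COc1cc(C2SCCCS2)cc(OC)c1OCc1ccccc1
F2 | step 11 | (3R,4R,5R)-3-[4-(benzyloxy)-3,5-dimethoxybenzyl]-4-{2-[4-(benzyloxy)-3,5-dimethoxyphenyl]-1,3-dithian-2-yl}-5-[(1R,2S,5R)-menthyloxy]oxolan-2-one | O=C1[C@H](Cc2cc(OC)c(OCc3ccccc3)c(OC)c2)[C@@H](C2(c3cc(OC)c(OCc4ccccc4)c(OC)c3)SCCCS2)[C@H](O[C@@H]2C[C@H](C)CC[C@H]2C(C)C)O1
F3 | step 11 | (2R,3R)-2-[4-(benzyloxy)-3,5-dimethoxybenzyl]-3-{2-[4-(benzyloxy)-3,5-dimethoxyphenyl]-1,3-dithian-2-yl}butane-1,4-diol | OC[C@H](Cc1cc(OC)c(OCc2ccccc2)c(OC)c1)[C@@H](C1(c2cc(OC)c(OCc3ccccc3)c(OC)c2)SCCCS1)CO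
F4 | step 11 | 2-[4-(benzyloxy)-3,5-dimethoxyphenyl]-2-{(3R,4R)-4-[4-(benzyloxy)-3,5-dimethoxybenzyl]oxolan-3-yl}-1,3-dithiane | COc1cc(C[C@H]2COC[C@@H]2C2(c3cc(OC)c(OCc4ccccc4)c(OC)c3)SCCCS2)cc(OC)c1OCc1ccccc1
F5 | step 11 | [(3R,4R)-4-(4-benzyloxy-3,5-dimethoxybenzyl)oxolan-3-yl](4-benzyloxy-3,5-dimethoxyphenyl)methanone | COc1cc(C[C@H]2COC[C@@H]2C(=O)c2cc(OC)c(OCc3ccccc3)c(OC)c2)cc(OC)c1OCc1ccccc1
F6 | step 11 | (S)-[(3R,4R)-4-(4-benzyloxy-3,5-dimethoxybenzyl)oxolan-3-yl](4-benzyloxy-3,5-dimethoxyphenyl)methanol | COc1cc(C[C@H]2COC[C@@H]2[C@H](O)c2cc(OC)c(OCc3ccccc3)c(OC)c2)cc(OC)c1OCc1ccccc1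
F7 | step 8 | racemic 4-[(3E)-5-(4-benzyloxy-3,5-dimethoxyphenyl)-1-(tert-butyldimethylsilyloxy)-2-hydroxypent-3-en-2-yl]-2,6-dimethoxyphenyl pivalate | CC(C)(C)[Si](C)(C)OCC(O)(c1cc(OC)c(OC(=O)C(C)(C)C)c(OC)c1)/C=C/Cc1cc(OC)c(OCc2ccccc2)c(OC)c1
F8 | step 8 | racemic 4-[(3E)-5-(4-benzyloxy-3,5-dimethoxyphenyl)-1,2-dihydroxypent-3-en-2-yl]-2,6-dimethoxyphenyl pivalate | OCC(O)(c1cc(OC)c(OC(=O)C(C)(C)C)c(OC)c1)/C=C/Cc1cc(OC)c(OCc2ccccc2)c(OC)c1
F9 | step 8 | (2S,3E)-5-(4-benzyloxy-3,5-dimethoxyphenyl)-2-hydroxy-2-(3,5-dimethoxy-4-pivaloyloxyphenyl)pent-3-enyl (S)-2-methoxy-2-phenylacetate | CO[C@H](C(=O)OC[C@@](O)(c1cc(OC)c(OC(=O)C(C)(C)C)c(OC)c1)/C=C/Cc1cc(OC)c(OCc2ccccc2)c(OC)c1)c1ccccc1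
F10 | step 8 | (2R,3E)-5-(4-benzyloxy-3,5-dimethoxyphenyl)-2-hydroxy-2-(3,5-dimethoxy-4-pivaloyloxyphenyl)pent-3-enyl (S)-2-methoxy-2-phenylacetate | CO[C@H](C(=O)OC[C@](O)(c1cc(OC)c(OC(=O)C(C)(C)C)c(OC)c1)/C=C/Cc1cc(OC)c(OCc2ccccc2)c(OC)c1)c1ccccc1
F11 | step 10 | 4-[(2S,3E)-5-(4-benzyloxy-3,5-dimethoxyphenyl)-2-hydroxy-1-(methoxymethoxy)pent-3-en-2-yl]-2,6-dimethoxyphenyl pivalate | COCOC[C@@](O)(c1cc(OC)c(OC(=O)C(C)(C)C)c(OC)c1)/C=C/Cc1cc(OC)c(OCc2ccccc2)c(OC)c1
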